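| setting | birch | cedar | Tuesday's | Saturday's |
|---|---|---|---|---|
| J | 0.040 M | 0.071 M | 0.050 M | 0.080 M |
| D | 1.02 equiv | 1.02 equiv | 1.02 equiv | 1.02 equiv |
| Z | 0.010 M | 0.010 M | 0.0100 M | 0.0100 M |
| remark | run made earlier | run made earlier |  |  |
| time |  |  | 20 min | 20 min |

- birch (time / min: G / %): 2.00: 51.3; 4.00: 58.0; 6.00: 59.7; 8.00: 60.3; 10.0: 61.1; 12.0: 61.0; 15.0: 61.2
- cedar (time / min: G / %): 1.00: 54.5; 1.50: 61.5; 2.50: 66.3; 4.00: 71.3; 6.00: 71.7; 10.0: 72.1; 15.0: 71.5

(standard deviation of a reading: 0.5 percentage points)

- each molecule carries two end groups: a chain counts once for every two ends that are left, dead ends included; the units are half of the end groups of the two monomers charged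

* which of the two ends with the longer chains by the average number of monomer units in a chain (unreacted monomers counted as chains of one) ("neither" if they lie within 10%) (Tuesday's / Saturday's / neither)
* average number of monomer units in a chain (unreacted monomers counted as chains of one) at the end, Tuesday's
* average number of monomer units in a chain (unreacted monomers counted as chains of one) at the end, Saturday's

1. Slowness is not what I read in these runs: birch's readings average 61.1% of G from 10.0 min on and cedar's 71.8% from 6.00 min on, with J still left in both, so by hand I expect the 20 min of Tuesday's and Saturday's to reach such a plateau and add nothing beyond it.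

2. With Z and the equivalents of D held, more J goes with a higher plateau, cedar's readings standing higher than birch's, so I suppose that D is lost in a step that does not involve J while linking goes with J. Of each D used, the share J/(J + a) then links. Summing to the end of D gives a = c(E − g)/ln(c/l), with c the J charged, l the J left, E the equivalents of D and g the fraction linked.

3. Birch gives 0.0173 M and cedar 0.0170 M, so I carry their mean as the loss level, the concentration of J at which D goes equally to links and to loss, 0.0172 M, a selectivity factor in concentration units.

4. Z and the equivalents of D stay as in birch and cedar, so I keep the loss level, and E stays at 1.02 equiv. The charge of J is the setting that differs. I start each flask from the nearer run's remainder and correct it once, taking the geometric mean of that remainder and exp(−c(E − g)/a). This gives G of 65.6% for Tuesday's and 73.7% for Saturday's.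

5. Each link removes two ends, dead ends still count, and so my lengths are 2.86 for Tuesday's and 3.71 for Saturday's.

6. The forecast names Saturday's as the longer, with 2.85 for Tuesday's and 3.7 for Saturday's, holding that “something kills the reaction within about 5 min”. Its constant of 0.0093 M belongs to a loss of ends, so it is a different quantity from my loss level.

7. Tuesday's ends at 2.80 and Saturday's at 3.67, so Saturday's has the longer chains, and at 200 min Saturday's still stands at 3.67. By the loss level 0.0172 M, the share of D that I reckon to link in Saturday's falls from 82.3% at the charge to 55.3% at the J finally left.

    D → Q (k = 0.00414 s⁻¹)
    D + Z → X (k = 0.240 L mol⁻¹ s⁻¹)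
    J + D → G (k = 0.330 L mol⁻¹ s⁻¹)

8. In the neighbour of Saturday's charged with 0.260 equiv of D, the loss level, with J held at its charge as an estimate for the whole of D, gives 21.4% of G and a length of 1.51. That neighbour flask gives 20.5% of G and a length of 1.48.

Readings and results were computed for substances that don't exist.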